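**Strategy.** Ring B (seven-membered) is not cyclised but grown from a cyclopentanone. In ring B the oxygen-bearing C6 and the methyl-bearing C8 are 1,3-related across C7H2, which is the polarity pattern of a silyl enol ether plus a ketene. Dichloroketene therefore adds [2+2] to the C6=C9 enol ether of a bicyclo[3.3.0]octadiene (a silyl dienol ether with no seven-membered ring), forming C6–C7 and C8–C9 together. Methyl addition at C8 and Grob cleavage of the old C6–C9 bond then unveil the hydroazulene. C1 is set by asymmetric conjugate addition; C6, C4, C5, C8 and C9 are relayed from it.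

Key step: step 6

Remark: atoms are numbered as in daucane (C1 quaternary carbon with the angular methyl, C2/C3 ring A methylenes, C4 carbinol carbon with isopropyl, C5 ring-fusion CH, C6 ester carbon, C7 CH2, C8 and C9 epoxide carbons, C10 CH2; ring A five-membered, ring B seven-membered), β is the face of the C1 methyl, and the ligand antipode in step 2 is assumed to be the one that gives (R)-6.

Step 1
Reactants: 1 3-ethoxycyclopent-2-en-1-one; 2 5-bromo-2-methylpent-2-ene
Product: 5 3-(4-methylpent-3-en-1-yl)cyclopent-2-en-1-one, via Grignard reagent 3 (not isolated), via bromomagnesium alkoxide 4 (not isolated)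
Conditions: Mg, THF, 25–40 °C; then 1, 0 °C; then 1 M HCl, 25 °C
Reagents that add atoms: water, O
Why: Stork–Danheiser sequence: 1,2-addition of the Grignard reagent to the vinylogous ester and acid hydrolysis with allylic transposition should give the 3-substituted enone; no stereocentre is formed.

Step 2
Reactants: 5 3-(4-methylpent-3-en-1-yl)cyclopent-2-en-1-one
Product: 6 (3R)-3-methyl-3-(4-methylpent-3-en-1-yl)cyclopentan-1-one
Conditions: Me3Al, copper thiophene-2-carboxylate CuO2CC4H3S (5 mol %), chiral binaphthol-based phosphoramidite ligand (10 mol %), Et2O, –30 °C; then 1 M HCl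
Reagents that add atoms: trimethylaluminium, C[Al](C)C
Why: Copper-catalysed asymmetric conjugate addition of Me3Al to a β-substituted cyclopentenone creates the quaternary C1 under control of the chiral phosphoramidite–copper complex, methyl being delivered to the enone face that gives the R ketone.

Step 3
Reactants: 6 (3R)-3-methyl-3-(4-methylpent-3-en-1-yl)cyclopentan-1-one
Product: 8 (3S)-3-methyl-3-(4-methyl-3-oxopentyl)cyclopentan-1-one, via alkylborane–borate adduct 7 (not isolated)
Conditions: BH3·THF (excess), THF, 0 → 25 °C; then Na2Cr2O7, H2SO4, H2O/Et2O, 25 °C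
Reagents that add atoms: chromic acid (from Na2Cr2O7/H2SO4), O[Cr](O)(=O)=O
Why: Brown hydroboration puts boron on the less substituted alkene carbon (the ring ketone is reduced to a borate at the same time) and chromic acid oxidises both the C–B and the C–O–B sites to ketones, so the side-chain carbonyl appears at C4 and C1 is untouched.

Step 4
Reactants: 8 (3S)-3-methyl-3-(4-methyl-3-oxopentyl)cyclopentan-1-one
Product: 10 (3aR)-3a-methyl-6-(propan-2-yl)-3,3a,4,5-tetrahydropentalen-1(2H)-one, via aldol adduct 9 (not isolated)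
Conditions: KOH, EtOH, 78 °C
Reagents that add atoms: none
Why: Intramolecular aldol condensation: only the aldol from C5 onto the C4 ketone can dehydrate to a conjugated enone whereas the bridged aldols revert, so the bicyclo[3.3.0]octenone should be the thermodynamic sink and no new stereocentre survives.

Step 5
Reactants: 10 (3aR)-3a-methyl-6-(propan-2-yl)-3,3a,4,5-tetrahydropentalen-1(2H)-one
Product: 12 tert-butyl(dimethyl){[(3aR)-3a-methyl-6-(propan-2-yl)-3,3a,4,5-tetrahydropentalen-1-yl]oxy}silane, via lithium dienolate 11 (not isolated)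
Conditions: LiN(iPr)2, THF, –78 °C; then TBSOTf, –78 → 0 °C
Reagents that add atoms: tert-butyldimethylsilyl trifluoromethanesulfonate, CC(C)(C)[Si](C)(C)OS(=O)(=O)C(F)(F)F
Why: Kinetic deprotonation of the enone at the α′-methylene C9 and O-silylation of the cross-conjugated dienolate give the 2-silyloxydiene; no stereocentre is formed.

Step 6
Reactants: 12 tert-butyl(dimethyl){[(3aR)-3a-methyl-6-(propan-2-yl)-3,3a,4,5-tetrahydropentalen-1-yl]oxy}silane
Product: 13 7,7-dichloro-6β-(tert-butyldimethylsilyloxy)-14-nor-6,9-cyclodauc-4-en-8-one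
Conditions: Cl2CHCOCl (slow addition), Et3N, hexane, 0 → 25 °C
Reagents that add atoms: dichloroacetyl chloride, ClC(Cl)C(Cl)=O
Why: Dichloroketene, formed in the flask by dehydrochlorination, undergoes a concerted but asynchronous [2+2] cycloaddition with the enol-ether double bond: its electrophilic carbonyl carbon (future C8) bonds to the nucleophilic β-carbon C9 while the CCl2 carbon (future C7) bonds to the silyloxy carbon C6. The closest known reaction type is the dichloroketene–silyl enol ether cycloaddition used for two-carbon ring expansion of cycloalkanones to cycloalkane-1,3-diones. The only ring closed is the cyclobutanone, by intermolecular suprafacial addition across C6=C9, which forces a cis ring fusion. The two new stereocentres C6 and C9 should arise by approach anti to the angular C1 methyl, but both are erased later (C6 becomes a carbonyl, C9 becomes sp2), so the facial outcome is immaterial. The step needs regioselectivity (C8 to C9, C7 to C6), which the polarity of the enol ether secures. It also needs chemoselectivity for the enol-ether alkene over the tetrasubstituted C4=C5 alkene, which the higher nucleophilicity of the enol ether and the s-trans-locked diene (no [4+2] possible) secure.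

Step 7
Reactants: 13 7,7-dichloro-6β-(tert-butyldimethylsilyloxy)-14-nor-6,9-cyclodauc-4-en-8-one
Product: 14 6β-(tert-butyldimethylsilyloxy)-14-nor-6,9-cyclodauc-4-en-8-one
Conditions: Zn dust, NH4Cl, MeOH, 25 °C
Reagents that add atoms: none
Why: Reductive dechlorination of the α,α-dichlorocyclobutanone by zinc (electron transfer to the C–Cl bonds next to the carbonyl, protonation of the zinc enolate) makes C7 a methylene without touching the silyl ether or the alkene.

Step 8
Reactants: 14 6β-(tert-butyldimethylsilyloxy)-14-nor-6,9-cyclodauc-4-en-8-one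
Product: 15 6β-(tert-butyldimethylsilyloxy)-6,9-cyclodauc-4-en-8-ol
Conditions: MeMgBr, CeCl3, THF, –78 °C; then aq. NH4Cl
Reagents that add atoms: methylmagnesium bromide, C[Mg]Br
Why: 1,2-Addition of the organocerium reagent from MeMgBr and CeCl3 to the strained, enolisable cyclobutanone brings in the C8 methyl; the C8 carbinol centre forms by attack on the less hindered face and is erased in step 9.

Step 9
Reactants: 15 6β-(tert-butyldimethylsilyloxy)-6,9-cyclodauc-4-en-8-ol
Product: 17 (8aR)-6,8a-dimethyl-3-(propan-2-yl)-1,2,8,8a-tetrahydroazulen-4(5H)-one, via tertiary mesylate 16 (not isolated)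
Conditions: MsCl, Et3N, CH2Cl2, –20 → 0 °C; pH 7 buffer
Reagents that add atoms: none
Why: Grob fragmentation: the tertiary mesylate ionises with push from the 1,3-related silyloxy oxygen and the strained ring-fusion bond C6–C9 (the bond to the more substituted carbon, the same one that breaks in the retro-aldol opening of 1-silyloxybicyclo[3.2.0]heptan-6-ones) should cleave to give the C6 ketone and the trisubstituted C8=C9 alkene while chloride takes the silyl group; no stereocentre is formed.

Step 10
Reactants: 17 (8aR)-6,8a-dimethyl-3-(propan-2-yl)-1,2,8,8a-tetrahydroazulen-4(5H)-one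
Product: 18 (4R,8aR)-6,8a-dimethyl-3-(propan-2-yl)-1,2,4,5,8,8a-hexahydroazulen-4-ol
Conditions: (S)-2-methyl-CBS-oxazaborolidine (20 mol %), catecholborane, toluene, –78 °C
Reagents that add atoms: none
Why: Corey–Bakshi–Shibata reduction: with the fully substituted alkenyl side of the enone as the large group the S catalyst should deliver hydride to the α-face of C6 (the face also left open by the angular methyl) and set the 6β (R) carbinol, and catecholborane does not touch the C8=C9 alkene.

Step 11
Reactants: 18 (4R,8aR)-6,8a-dimethyl-3-(propan-2-yl)-1,2,4,5,8,8a-hexahydroazulen-4-ol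
Product: 19 4β,5β-epoxydauc-8-en-6β-ol
Conditions: VO(acac)2 (5 mol %), tBuOOH (1.05 equiv), CH2Cl2, 0 °C
Reagents that add atoms: tert-butyl hydroperoxide, CC(C)(C)OO
Why: Vanadium-catalysed hydroxyl-directed epoxidation: the vanadium peroxide bound to the 6β-alkoxide delivers oxygen to the β-face of the allylic C4=C5 alkene and so sets C4 and C5, while the homoallylic C8=C9 alkene should react much more slowly with one equivalent of oxidant.

Step 12
Reactants: 19 4β,5β-epoxydauc-8-en-6β-ol
Product: 21 4β-(trimethylsilyloxy)-5αH-dauc-8-en-6-one, via silylated epoxy alcohol 20 (not isolated)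
Conditions: TMSOTf (2.2 equiv), iPr2NEt, CH2Cl2, –78 → –40 °C; pH 7 buffer
Reagents that add atoms: trimethylsilyl trifluoromethanesulfonate, C[Si](C)(C)OS(=O)(=O)C(F)(F)F
Why: Non-aldol aldol (semipinacol) rearrangement of the 2,3-epoxy alcohol silyl ether: TMSOTf activates the epoxide and the C6 hydride, antiperiplanar to the C5–O bond because 6-O and the epoxide are syn, shifts to the α-face of C5 with inversion, which sets the trans ring fusion, regenerates the C6 ketone and leaves the epoxide oxygen on C4 as the β-silyl ether.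

Step 13
Reactants: 21 4β-(trimethylsilyloxy)-5αH-dauc-8-en-6-one
Product: 22 4β-(trimethylsilyloxy)-5αH-dauc-8-en-6β-ol
Conditions: LiBH(s-Bu)3, THF, –78 °C; then H2O
Reagents that add atoms: none
Why: Ketone reduction by a bulky trialkylborohydride: hydride should enter C6 from the α-face, anti to the 1,3-related axial C1 methyl (equatorial attack), and give the axial 6β-alcohol.

Step 14
Reactants: 22 4β-(trimethylsilyloxy)-5αH-dauc-8-en-6β-ol; 23 4-acetoxybenzoic acid
Product: 24 4β-(trimethylsilyloxy)-5αH-dauc-8-en-6β-yl 4-acetoxybenzoate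
Conditions: DCC, DMAP, CH2Cl2, 25 → 40 °C
Reagents that add atoms: none
Why: Steglich esterification: the DMAP-activated acyl donor acylates the secondary 6β-hydroxyl with retention of configuration while the tertiary silyl ether is inert.

Step 15
Reactants: 24 4β-(trimethylsilyloxy)-5αH-dauc-8-en-6β-yl 4-acetoxybenzoate
Product: 25 8α,9α-epoxy-4β-(trimethylsilyloxy)-5αH-daucan-6β-yl 4-acetoxybenzoate
Conditions: mCPBA, NaHCO3, CH2Cl2, 0 °C
Reagents that add atoms: meta-chloroperoxybenzoic acid, OOC(=O)c1cccc(Cl)c1
Why: Prilezhaev epoxidation of the only remaining alkene: the peracid should attack the α-face of C8=C9 because the β-face is screened by the angular methyl and the axial 6β-aroyloxy group, which sets C8 and C9.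

Step 16
Reactants: 25 8α,9α-epoxy-4β-(trimethylsilyloxy)-5αH-daucan-6β-yl 4-acetoxybenzoate
Product: 26 8α,9α-epoxy-4β-hydroxy-5αH-daucan-6β-yl 4-hydroxybenzoate
Conditions: K2CO3, MeOH, 0 → 25 °C
Reagents that add atoms: none
Why: Base-catalysed methanolysis removes the phenolic acetate and the labile tertiary trimethylsilyl ether, whereas the hindered benzoate (deactivated as the phenoxide) and the epoxide should not be attacked; no stereocentre is touched.

**Compound list**

1 | 3-ethoxycyclopent-2-en-1-one | CCOC1=CC(=O)CC1 | starting material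
2 | 5-bromo-2-methylpent-2-ene | CC(C)=CCCBr | starting material
3 | (4-methylpent-3-en-1-yl)magnesium bromide (not isolated) | CC(C)=CCC[Mg]Br | intermediate
4 | bromomagnesium 3-ethoxy-1-(4-methylpent-3-en-1-yl)cyclopent-2-en-1-olate (not isolated) | CCOC1=CC(CCC=C(C)C)(O[Mg]Br)CC1 | intermediate
5 | 3-(4-methylpent-3-en-1-yl)cyclopent-2-en-1-one | CC(C)=CCCC1=CC(=O)CC1 | intermediate
6 | (3R)-3-methyl-3-(4-methylpent-3-en-1-yl)cyclopentan-1-one | CC(C)=CCC[C@]1(C)CCC(=O)C1 | intermediate
7 | alkylborane–borate adduct of 6, boron on the secondary side-chain carbon and on the ring oxygen, drawn with monomeric BH2 groups (not isolated) | CC(C)C(B)CC[C@]1(C)CCC(OB)C1 | intermediate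
8 | (3S)-3-methyl-3-(4-methyl-3-oxopentyl)cyclopentan-1-one | CC(C)C(=O)CC[C@]1(C)CCC(=O)C1 | intermediate
9 | aldol adduct, 6-hydroxy-3a-methyl-6-(propan-2-yl)hexahydropentalen-1(2H)-one (not isolated) | CC(C)C1(O)CC[C@]2(C)CCC(=O)C12 | intermediate
10 | (3aR)-3a-methyl-6-(propan-2-yl)-3,3a,4,5-tetrahydropentalen-1(2H)-one | CC(C)C1=C2C(=O)CC[C@@]2(C)CC1 | intermediate
11 | lithium dienolate of 10, deprotonated at C9 (not isolated) | CC(C)C1=C2C(O[Li])=CC[C@@]2(C)CC1 | intermediate
12 | tert-butyl(dimethyl){[(3aR)-3a-methyl-6-(propan-2-yl)-3,3a,4,5-tetrahydropentalen-1-yl]oxy}silane | CC(C)C1=C2C(O[Si](C)(C)C(C)(C)C)=CC[C@@]2(C)CC1 | intermediate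
13 | 7,7-dichloro-6β-(tert-butyldimethylsilyloxy)-14-nor-6,9-cyclodauc-4-en-8-one (cyclobutanone cis-fused on the α-face, 9β-H) | CC(C)C1=C2[C@@]3(O[Si](C)(C)C(C)(C)C)C(Cl)(Cl)C(=O)[C@H]3C[C@@]2(C)CC1 | intermediate
14 | 6β-(tert-butyldimethylsilyloxy)-14-nor-6,9-cyclodauc-4-en-8-one | CC(C)C1=C2[C@@]3(O[Si](C)(C)C(C)(C)C)CC(=O)[C@H]3C[C@@]2(C)CC1 | intermediate
15 | 6β-(tert-butyldimethylsilyloxy)-6,9-cyclodauc-4-en-8-ol (C8 configuration inconsequential) | CC(C)C1=C2[C@@]3(O[Si](C)(C)C(C)(C)C)CC(C)(O)[C@H]3C[C@@]2(C)CC1 | intermediate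
16 | 8-methanesulfonate of 15 (not isolated) | CC(C)C1=C2[C@@]3(O[Si](C)(C)C(C)(C)C)CC(C)(OS(C)(=O)=O)[C@H]3C[C@@]2(C)CC1 | intermediate
17 | (8aR)-6,8a-dimethyl-3-(propan-2-yl)-1,2,8,8a-tetrahydroazulen-4(5H)-one (dauca-4,8-dien-6-one) | CC(C)C1=C2C(=O)CC(C)=CC[C@@]2(C)CC1 | intermediate
18 | (4R,8aR)-6,8a-dimethyl-3-(propan-2-yl)-1,2,4,5,8,8a-hexahydroazulen-4-ol (dauca-4,8-dien-6β-ol) | CC(C)C1=C2[C@H](O)CC(C)=CC[C@@]2(C)CC1 | intermediate
19 | 4β,5β-epoxydauc-8-en-6β-ol | CC(C)[C@]12CC[C@]3(C)CC=C(C)C[C@@H](O)[C@@]31O2 | intermediate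
20 | 6-O-trimethylsilyl ether of 19 (not isolated) | CC(C)[C@]12CC[C@]3(C)CC=C(C)C[C@@H](O[Si](C)(C)C)[C@@]31O2 | intermediate
21 | 4β-(trimethylsilyloxy)-5αH-dauc-8-en-6-one (trans-fused) | CC(C)[C@]1(O[Si](C)(C)C)CC[C@]2(C)CC=C(C)CC(=O)[C@H]21 | intermediate
22 | 4β-(trimethylsilyloxy)-5αH-dauc-8-en-6β-ol | CC(C)[C@]1(O[Si](C)(C)C)CC[C@]2(C)CC=C(C)C[C@@H](O)[C@H]21 | intermediate
23 | 4-acetoxybenzoic acid | CC(=O)Oc1ccc(cc1)C(O)=O | starting material
24 | 4β-(trimethylsilyloxy)-5αH-dauc-8-en-6β-yl 4-acetoxybenzoate | CC(C)[C@]1(O[Si](C)(C)C)CC[C@]2(C)CC=C(C)C[C@@H](OC(=O)c3ccc(OC(C)=O)cc3)[C@H]21 | intermediate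
25 | 8α,9α-epoxy-4β-(trimethylsilyloxy)-5αH-daucan-6β-yl 4-acetoxybenzoate | CC(C)[C@]1(O[Si](C)(C)C)CC[C@]2(C)C[C@@H]3O[C@]3(C)C[C@@H](OC(=O)c3ccc(OC(C)=O)cc3)[C@H]21 | intermediate
26 | 8α,9α-epoxy-4β-hydroxy-5αH-daucan-6β-yl 4-hydroxybenzoate (CNP0163817.3) | CC(C)[C@]1(O)CC[C@]2(C)C[C@@H]3O[C@]3(C)C[C@@H](OC(=O)c3ccc(O)cc3)[C@H]21 | target

Total step count: 16. Longest linear sequence: 16 steps (1 to 26); 2 enters in step 1 and 23 in step 14.

**Steps most likely to fail**

Step 9 (fragmentation). The process at risk is cleavage of the wrong cyclobutane bond (C6–C7, which would leave an isopropenyl cyclopentanone) or simple elimination of the tertiary sulfonate. The fallback gives up the C8 carbinol and opens the ring by retro-aldol. It sets out from 14: anhydrous fluoride (tris(dimethylamino)sulfonium difluorotrimethylsilicate, THF, –78 → –20 °C) frees the C6 alkoxide in the presence of N-(5-chloropyridin-2-yl)bis(trifluoromethanesulfonyl)imide. Retro-aldol cleavage of the C6–C9 bond should give the C8–C9 enolate regiospecifically, which is trapped as (8aR)-8a-methyl-4-oxo-3-(propan-2-yl)-1,2,4,5,8,8a-hexahydroazulen-6-yl trifluoromethanesulfonate F1. Coupling of F1 with Me2CuLi (THF, –78 °C) replaces triflate by methyl and comes back to the route at 17.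

Step 12 (rearrangement). The process at risk is ionisation of the tetrasubstituted epoxide at C4 instead of C5, or migration of C7 instead of hydride (ring contraction). The fallback makes the C5–O bond the only one that can break. It sets out from 19: Dess–Martin oxidation gives 4β,5β-epoxydauc-8-en-6-one F2. SmI2 in THF/MeOH at –90 °C cleaves only the bond between the α-carbon and oxygen and should give 4β-hydroxy-5αH-dauc-8-en-6-one F3. C5 is protonated on the α-face, away from the samarium-bound 4β-alkoxide; this is also the thermodynamically preferred trans fusion, with C6 anti to the isopropyl group. Silylation of F3 with TMSCl/imidazole comes back to the route at 21.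

Step 13 (ketone reduction). The process at risk is poor facial selectivity, hydride entering from the β-face and giving the equatorial alcohol. The fallback corrects the centre by inversion instead of by reduction. It sets out from 21: the epimer that forms (or is made on purpose with a small hydride such as NaBH4), 4β-(trimethylsilyloxy)-5αH-dauc-8-en-6α-ol F4, is esterified with 23 under Mitsunobu conditions (PPh3, diisopropyl azodicarboxylate, toluene, 0 → 25 °C). This inverts C6 and comes back to the route at 24.

**Further compounds**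

F1 | step 9 | (8aR)-8a-methyl-4-oxo-3-(propan-2-yl)-1,2,4,5,8,8a-hexahydroazulen-6-yl trifluoromethanesulfonate | CC(C)C1=C2C(=O)CC(OS(=O)(=O)C(F)(F)F)=CC[C@@]2(C)CC1
F2 | step 12 | 4β,5β-epoxydauc-8-en-6-one | CC(C)[C@]12CC[C@]3(C)CC=C(C)CC(=O)[C@@]31O2
F3 | step 12 | 4β-hydroxy-5αH-dauc-8-en-6-one | CC(C)[C@]1(O)CC[C@]2(C)CC=C(C)CC(=O)[C@H]21
F4 | step 13 | 4β-(trimethylsilyloxy)-5αH-dauc-8-en-6α-ol | CC(C)[C@]1(O[Si](C)(C)C)CC[C@]2(C)CC=C(C)C[C@H](O)[C@H]21
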